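The retrosynthesis cuts the C15'–C16' bond (carbinol carbon to ethyl) first. It then cuts the C1'–C5 bond between the benzylic CH2 and the ring; the side chain is counted from C1' at the ring to C17'.
Enabling feature: C1' is an unbranched primary sp3 carbon on C5 of the benzene ring. C5 is the one position meta to both oxygen-bearing carbons (C1, C3), so electrophilic alkylation cannot reach it. C1' is therefore generated as a primary radical from a carboxyl group, and C5 is addressed as a C–Br site.
Forward: the ring is bought as 5-bromoresorcinol and the fourteen CH2 groups as monomethyl hexadecanedioate. The N-hydroxyphthalimide ester of the half-ester and the aryl bromide are joined by nickel-electrocatalytic decarboxylative arylation, which assembles 21 of the 23 carbons in one event.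
The distal methyl ester is carried as a latent aldehyde, then reduced and ethylated. Hydrogenolysis of the two benzyl ethers ends the route, and no ring is formed at any stage.
Stereochemistry: the single centre C15' (S) comes from catalyst control, by Si-face addition of ZnEt2 to the aldehyde under Ti(OiPr)4 and a (1R,2R)-bis(triflamide) ligand. It is set after the coupling, so the alcohol never needs protection.
Key step: step 3

Assumption: 5-bromoresorcinol and monomethyl hexadecanedioate are taken to be catalogue compounds.

Step 1
Reactants: 1 5-bromobenzene-1,3-diol (5-bromoresorcinol)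
Product: 2 1,3-bis(benzyloxy)-5-bromobenzene
Conditions: BnBr (2.3 equiv), K2CO3 (3 equiv), acetone, reflux
Reagents that add atoms: benzyl bromide, BrCc1ccccc1
Why: Williamson ether synthesis, in which the two phenoxides formed with K2CO3 should displace bromide from benzyl bromide by SN2 while the aryl C–Br bond stays inert.

Step 2
Reactants: 3 16-methoxy-16-oxohexadecanoic acid (monomethyl hexadecanedioate)
Product: 4 1-(1,3-dioxoisoindolin-2-yl) 16-methyl hexadecanedioate
Conditions: N-hydroxyphthalimide (1.1 equiv), N,N'-diisopropylcarbodiimide (1.1 equiv), DMAP (10 mol%), CH2Cl2, rt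
Reagents that add atoms: N-hydroxyphthalimide, O=C1c2ccccc2C(=O)N1O
Why: Carbodiimide-mediated esterification (Steglich type), in which the carbodiimide activates the only free carboxyl group toward the acidic N–OH nucleophile and the distal methyl ester is untouched.

Step 3
Reactants: 4 1-(1,3-dioxoisoindolin-2-yl) 16-methyl hexadecanedioate; 2 1,3-bis(benzyloxy)-5-bromobenzene
Product: 5 methyl 15-[3,5-bis(benzyloxy)phenyl]pentadecanoate
Conditions: 4 (1.5 equiv), 2 (1.0 equiv), NiCl2·6H2O (20 mol%), 2,2'-bipyridine (20 mol%), AgNO3 (0.3 equiv), DMF, undivided cell, Mg anode / reticulated vitreous carbon cathode, constant current, ca. 2.5 F/mol, rt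
Reagents that add atoms: none
Why: Cathodic reduction gives low-valent (2,2'-bipyridine)nickel, which inserts into the C5–Br bond of 2 to give a divalent aryl nickel bromide, while single-electron transfer to the phthalimide unit of 4 breaks the N–O bond and, after loss of CO2, releases the primary C1' radical; capture of this radical gives a trivalent aryl(alkyl)nickel that forms the C1'–C5 bond by reductive elimination, and the monovalent nickel left behind is reduced again at the cathode while the Mg anode is consumed. The closest known reaction type is the nickel-electrocatalytic decarboxylative arylation of N-hydroxyphthalimide esters, a reductive cross-electrophile coupling run on a cathode coated in situ with silver nanoparticles from AgNO3 and established for primary alkyl esters with aryl bromides and iodides. No ring is closed and no stereocentre is created. The step needs cross-selectivity over biaryl formation, radical dimerisation and hydrogen abstraction, which the current-limited radical generation, the silver layer and the excess of 4 should secure. The site on the ring is fixed by the bromine at C5, and the linear connectivity by fast reductive elimination at bipyridine-ligated nickel, which should outrun β-hydride elimination and chain walking. The methyl ester and the benzyl ethers lie outside the working potential and should pass unchanged.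

Step 4
Reactants: 5 methyl 15-[3,5-bis(benzyloxy)phenyl]pentadecanoate
Product: 6 15-[3,5-bis(benzyloxy)phenyl]pentadecanal
Conditions: iBu2AlH (1.1 equiv), CH2Cl2, −78 °C; then MeOH, aq. potassium sodium tartrate
Reagents that add atoms: none
Why: Partial reduction of an ester with iBu2AlH, in which the hydride adduct should not collapse at −78 °C, so the aldehyde is released only on work-up and the benzyl ethers are inert to the hydride.

Step 5
Reactants: 6 15-[3,5-bis(benzyloxy)phenyl]pentadecanal
Product: 7 (3S)-17-[3,5-bis(benzyloxy)phenyl]heptadecan-3-ol
Conditions: ZnEt2 (1 M in hexanes, 2.5 equiv), Ti(OiPr)4 (1.2 equiv), (1R,2R)-N,N'-(cyclohexane-1,2-diyl)bis(trifluoromethanesulfonamide) (8 mol%), toluene, −20 °C; then 1 M HCl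
Reagents that add atoms: diethylzinc, CC[Zn]CC
Why: Titanium-mediated catalytic enantioselective dialkylzinc addition to an aldehyde, in which the chiral titanium bis(sulfonamide) complex of the (1R,2R)-ligand is known to deliver ethyl to the Si face of aldehydes, unbranched aliphatic ones included, which sets C15' as S (OH > C14' chain > ethyl > H).

Step 6
Reactants: 7 (3S)-17-[3,5-bis(benzyloxy)phenyl]heptadecan-3-ol
Product: 8 Hansfordiol C, 5-[(15S)-15-hydroxyheptadecyl]benzene-1,3-diol
Conditions: H2 (1 atm), 10% Pd/C, EtOAc/MeOH, rt
Reagents that add atoms: none
Why: Catalytic hydrogenolysis of benzyl aryl ethers, in which both benzylic C–O bonds should be cleaved on the palladium surface while the non-benzylic secondary alcohol, its stereocentre and the arene are not affected.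

Compound list
1 | 5-bromobenzene-1,3-diol (5-bromoresorcinol) | Oc1cc(O)cc(Br)c1 | starting material
2 | 1,3-bis(benzyloxy)-5-bromobenzene | Brc1cc(OCc2ccccc2)cc(OCc2ccccc2)c1 | intermediate
3 | 16-methoxy-16-oxohexadecanoic acid (monomethyl hexadecanedioate) | COC(=O)CCCCCCCCCCCCCCC(=O)O | starting material
4 | 1-(1,3-dioxoisoindolin-2-yl) 16-methyl hexadecanedioate | COC(=O)CCCCCCCCCCCCCCC(=O)ON1C(=O)c2ccccc2C1=O | intermediate
5 | methyl 15-[3,5-bis(benzyloxy)phenyl]pentadecanoate | COC(=O)CCCCCCCCCCCCCCc1cc(OCc2ccccc2)cc(OCc2ccccc2)c1 | intermediate
6 | 15-[3,5-bis(benzyloxy)phenyl]pentadecanal | O=CCCCCCCCCCCCCCCc1cc(OCc2ccccc2)cc(OCc2ccccc2)c1 | intermediate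
7 | (3S)-17-[3,5-bis(benzyloxy)phenyl]heptadecan-3-ol | CC[C@H](O)CCCCCCCCCCCCCCc1cc(OCc2ccccc2)cc(OCc2ccccc2)c1 | intermediate
8 | Hansfordiol C, 5-[(15S)-15-hydroxyheptadecyl]benzene-1,3-diol | CC[C@H](O)CCCCCCCCCCCCCCc1cc(O)cc(O)c1 | target

Total step count: 6. Longest linear sequence: 5 steps (3 to 4 to 5 to 6 to 7 to 8).

Steps most likely to fail

**Step 3.**
- The primary radical may be lost to hydrogen abstraction or dimerisation before the aryl nickel species captures it.
- The aryl bromide may undergo reductive homocoupling or hydrodebromination, and the Mg anode may passivate.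
- The fallback sets out from 4 and comes back at 5. It replaces radical capture at nickel by a two-electron transmetalation.
- Copper-catalysed decarboxylative borylation of 4 (Cu(acac)2, B2pin2, LiOH·H2O, MgCl2, dioxane/DMF, rt) should give methyl 15-(4,4,5,5-tetramethyl-1,3,2-dioxaborolan-2-yl)pentadecanoate F1.
- KHF2 in MeOH/H2O should turn this into potassium trifluoro(15-methoxy-15-oxopentadecyl)borate F2.
- Suzuki–Miyaura coupling of this salt with 2 (Pd(OAc)2, RuPhos, K2CO3, toluene/H2O, 80 °C) should give 5.

**Step 5.**
- Facial selectivity may be eroded because the unbranched aldehyde offers little steric bias.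
- Uncatalysed background ethylation, or β-hydride transfer that reduces the aldehyde, may also compete.
- The fallback sets out from 6 and comes back at 7. It exchanges catalyst control for enzymatic resolution.
- EtMgBr (THF, −78 °C) should give racemic 17-[3,5-bis(benzyloxy)phenyl]heptadecan-3-ol F3.
- Immobilised Candida antarctica lipase B with vinyl acetate (MTBE, 30 °C) should acylate the R enantiomer, whose ethyl group fits the small pocket of the enzyme. This gives (3R)-17-[3,5-bis(benzyloxy)phenyl]heptadecan-3-yl acetate F4.
- The acetate is removed by chromatography, and the unreacted S alcohol 7 remains.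

**Step 4.**
- The waxy ester may precipitate at low temperature.
- The hydride adduct may collapse early, which leads to over-reduction alongside incomplete conversion.
- The fallback sets out from 5 and comes back at 6. It replaces the partial reduction by a full reduction followed by re-oxidation.
- LiAlH4 (THF, 0 °C) should give 15-[3,5-bis(benzyloxy)phenyl]pentadecan-1-ol F5.
- Dess–Martin periodinane (CH2Cl2, rt) should oxidise this alcohol to 6.

Further compounds
F1 | step 3 | methyl 15-(4,4,5,5-tetramethyl-1,3,2-dioxaborolan-2-yl)pentadecanoate | COC(=O)CCCCCCCCCCCCCCB1OC(C)(C)C(C)(C)O1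
F2 | step 3 | potassium trifluoro(15-methoxy-15-oxopentadecyl)borate | COC(=O)CCCCCCCCCCCCCC[B-](F)(F)F.[K+]
F3 | step 5 | racemic 17-[3,5-bis(benzyloxy)phenyl]heptadecan-3-ol | CCC(O)CCCCCCCCCCCCCCc1cc(OCc2ccccc2)cc(OCc2ccccc2)c1
F4 | step 5 | (3R)-17-[3,5-bis(benzyloxy)phenyl]heptadecan-3-yl acetate | CC[C@@H](OC(C)=O)CCCCCCCCCCCCCCc1cc(OCc2ccccc2)cc(OCc2ccccc2)c1
F5 | step 4 | 15-[3,5-bis(benzyloxy)phenyl]pentadecan-1-ol | OCCCCCCCCCCCCCCCc1cc(OCc2ccccc2)cc(OCc2ccccc2)c1
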